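**Plan**

- Retrosynthesis: remove the C13 acetate; cut the lactone at C16 (O14–C16 and C15–C16, CO insertion into a diol enol triflate, i.e. a β-hydroxy methyl ketone); cut O–C14 and C15–C1 together; cut C13–C14 of the 14-membered ring (alkenylzinc plus enal); cut C1–C2 (acetylide plus epoxy triflate) back to farnesol.
- Enabling feature: the lactone atoms O–C14–C1–C15 are the O1–C5–C4–C3 atoms of a 2-isoxazoline, and the C13 oxygen sits next to C14. The trans ring fusion with O13, O14 and C15 all syn is therefore the retron of a hydroxyl-directed nitrile oxide [3+2] cycloaddition to an (E)-C1=C14 allylic alcohol in the 14-membered ring.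
- Forward: farnesol (C2–C13 and the three methyls) → 3,4-epoxide → C1/C14 alkyne → C13 enal → 14-membered ring closed at C13–C14 → isoxazoline across C1/C14 → lactone ring by CO insertion → acetate.
- Stereochemistry: C3/C4 from Sharpless epoxidation; C13 from the amino-alcohol-catalysed macrocyclisation; C14 and C1 both relayed from C13 in the cycloaddition (chelate-controlled face, suprafacial addition to the E olefin).
- Olefin geometry: C7=C8 from farnesol, C11=C12 from E-selective SeO2 oxidation, C1=C14 from syn hydroboration.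

Key step: step 7

Remark: cembrane numbering is used (C1 ring-fusion CH, C2 CH2, C3/C4 epoxide, C13 CH–OAc, C14 lactone CH–O, C15 α-carbon, C16 C=O, C17 exocyclic CH2); the sense of induction of (+)-DAIB is assumed from the accepted facial model of this ligand with enals.

**Route**

Step 1
Reactants: 1 (2E,6E)-farnesol
Product: 2 [(2S,3S)-3-[(3E)-4,8-dimethylnona-3,7-dien-1-yl]-3-methyloxiran-2-yl]methanol
Conditions: Ti(OiPr)4 (5 mol %), L-(+)-diethyl tartrate (6 mol %), t-BuOOH (anhydrous, 2 equiv), 4 Å MS, CH2Cl2, −20 °C
Reagents that add atoms: tert-butyl hydroperoxide CC(C)(C)OO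
Why: Sharpless asymmetric epoxidation, in which the titanium tartrate complex should epoxidise only the allylic 2,3-olefin and, with the L-(+)-tartrate, deliver oxygen to the face that gives the (2S,3S)-epoxide, setting C3 and C4 of the target.

Step 2
Reactants: 2 (2S,3S)-2,3-epoxyfarnesol
Product: 3 [(2S,3S)-3-[(3E)-4,8-dimethylnona-3,7-dien-1-yl]-3-methyloxiran-2-yl]methyl trifluoromethanesulfonate
Conditions: Tf2O, 2,6-lutidine, CH2Cl2, −78 °C; cold aq NaHCO3 work-up, used at once
Reagents that add atoms: triflic anhydride O=S(=O)(OS(=O)(=O)C(F)(F)F)C(F)(F)F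
Why: O-sulfonylation of the primary alcohol at low temperature touches no stereocentre and turns C2 into an electrophile reactive enough for acetylide alkylation below −20 °C.

Step 3
Reactants: 3 epoxy triflate; 4 (trimethylsilyl)acetylene
Product: 7 (2S,3S)-2-[(3E)-4,8-dimethylnona-3,7-dien-1-yl]-2-methyl-3-(prop-2-yn-1-yl)oxirane, via lithium (trimethylsilyl)acetylide 5 (not isolated), via silylated alkyne 6 (not isolated)
Conditions: 4, n-BuLi, THF, −78 °C; DMPU, then 3, −78 → −20 °C; then MeOH, K2CO3 (cat.), rt
Reagents that add atoms: none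
Why: SN2 alkylation of the lithium acetylide by the primary triflate, which without a Lewis acid should outrun opening of the trisubstituted epoxide, followed by methanolysis of the alkynyl–silicon bond in the same flask, forms C1–C2 and brings in C1 and C14.

Step 4
Reactants: 7 epoxy enyne
Product: 8 (2E,6E)-2,6-dimethyl-9-[(2S,3S)-2-methyl-3-(prop-2-yn-1-yl)oxiran-2-yl]nona-2,6-dien-1-ol
Conditions: SeO2 (0.3 equiv), t-BuOOH (3 equiv), CH2Cl2, 0 °C → rt
Reagents that add atoms: selenium dioxide O=[Se]=O (oxygen carrier); tert-butyl hydroperoxide CC(C)(C)OO (terminal oxygen source)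
Why: selenium dioxide allylic oxidation (ene reaction, then [2,3]-sigmatropic shift) should occur at the terminal trisubstituted olefin and E-selectively at its trans methyl group, giving the (E)-allylic alcohol whose carbon becomes C13; any enal formed alongside is the product of step 5 and is carried forward.

Step 5
Reactants: 8 allylic alcohol
Product: 9 (2E,6E)-2,6-dimethyl-9-[(2S,3S)-2-methyl-3-(prop-2-yn-1-yl)oxiran-2-yl]nona-2,6-dienal
Conditions: activated MnO2 (excess), CH2Cl2, rt
Reagents that add atoms: none
Why: MnO2 oxidises allylic alcohols selectively and should leave the epoxide, the alkyne and the olefin geometry untouched.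

Step 6
Reactants: 9 ynal
Product: 12 (1S,3E,5R,6E,10E,14S)-6,10,14-trimethyl-15-oxabicyclo[12.1.0]pentadeca-3,6,10-trien-5-ol [(3S,4S,13R)-3,4-epoxy-15,16,17-trinorcembra-1(14)E,7E,11E-trien-13-ol], via alkenyl(dicyclohexyl)borane 10 (not isolated), via alkenyl(ethyl)zinc 11 (not isolated)
Conditions: Cy2BH (1.05 equiv), hexane, 0 °C → rt; slow addition to Et2Zn (2 equiv), (+)-DAIB (5 mol %), hexane, 0 °C, final 0.005 M; aq NH4Cl
Reagents that add atoms: none
Why: syn, anti-Markovnikov hydroboration of the terminal alkyne, boron-to-zinc exchange and amino-alcohol-catalysed 1,2-addition of the (E)-alkenylzinc to the enal under high dilution should close the 14-membered ring at C13–C14, with the E geometry of C1=C14 fixed by the hydroboration and C13 set by the ligand, (+)-DAIB being expected to give the (13R)-alcohol.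

Step 7
Reactants: 12 macrocyclic (E)-allylic alcohol; 13 acetaldoxime
Product: 17 (1S,3S,4S,13S,14S,7E,11E)-3,4-epoxy-13-hydroxy 14-membered ring trans-fused at C1–C14 to a 3-methyl-4,5-dihydroisoxazole (ring O on C14; C15 bearing methyl C17 on C1), via N-hydroxyacetimidoyl chloride 14 (not isolated), via bromomagnesium alkoxide 15 (not isolated), via acetonitrile oxide 16 (not isolated)
Conditions: 13, t-BuOCl, CH2Cl2, −78 °C; this solution added over 2 h to 12, i-PrOH (3.3 equiv), EtMgBr (3.0 equiv), CH2Cl2, 0 °C → rt; aq NH4Cl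
Reagents that add atoms: none
Why: Acetonitrile oxide 16, released from 14 by the magnesium alkoxides, should add to the C1=C14 double bond in a concerted, suprafacial 1,3-dipolar cycloaddition inside a magnesium chelate that links the C13 alkoxide of 15 to the oxygen terminus of the dipole; the closest known reaction type is the magnesium-alkoxide-directed nitrile oxide cycloaddition to secondary allylic alcohols used for aldol-type polyketide fragments. The only ring closed is the 2-isoxazoline, formed by an intermolecular [3+2] cycloaddition in which O–C14 and C15–C1 are made together (no exo or endo closure is involved), and its O1–C5–C4–C3 atoms are the O–C14–C1–C15 atoms of the lactone. C14 is set by the chelate: with the C13–O bond outside on the attacked face, H13 inside and C12 anti, the dipole oxygen should be delivered syn to the C13 oxygen, and this is also the peripheral face of the trans-cycloalkene because C12 and C2 lie on the other side. C1 follows from C14 because both bonds form on the same face of the E olefin, which gives the trans-4,5-disubstituted isoxazoline and hence the trans ring fusion. The step needs regioselectivity (oxygen on C14, the carbon nearer the hydroxyl), which the chelate enforces; chemoselectivity for the disubstituted C1=C14 over the trisubstituted C7=C8 and C11=C12 olefins, which their low dipolarophilicity and the rate acceleration of the chelated olefin should provide; and face selectivity, which rests on the C13 stereocentre as described. Slow addition of 14 keeps the dipole concentration low so that capture outruns dimerisation.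

Step 8
Reactants: 17 isoxazoline
Product: 19 (1R,3S,4S,13S,14S,7E,11E)-1-acetyl-3,4-epoxy-13,14-dihydroxy 14-membered ring (same spatial arrangement at C1 as in 17; the descriptor changes with the priorities), via hydroxy ketimine 18 (not isolated)
Conditions: SmI2 (2.5 equiv), THF, 0 °C; then B(OH)3, MeOH/H2O, rt
Reagents that add atoms: water O
Why: two-electron reduction of the N–O bond by SmI2 gives the β-hydroxy ketimine, which boric acid should hydrolyse to the ketone under near-neutral conditions that neither epimerise C1 nor open the epoxide (isoxazoline as a masked aldol).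

Step 9
Reactants: 19 dihydroxy ketone
Product: 20 13,14-bis(triethylsilyl) ether of 19
Conditions: Et3SiCl, imidazole, DMAP (cat.), DMF, 0 °C → rt
Reagents that add atoms: chlorotriethylsilane CC[Si](Cl)(CC)CC
Why: standard silylation of both secondary alcohols, so that the following enolisation meets no acidic O–H and no retro-aldol pathway.

Step 10
Reactants: 20 bis(silyl) ether ketone
Product: 22 (1R,3S,4S,13S,14S,7E,11E)-3,4-epoxy-13,14-dihydroxy 14-membered ring bearing a 1-(trifluoromethanesulfonyloxy)ethenyl group at C1, via bis(triethylsilyl) enol triflate 21 (not isolated)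
Conditions: KN(SiMe3)2 (1.2 equiv), THF, −78 °C; N-(5-chloropyridin-2-yl)bis(trifluoromethanesulfonyl)imide, −78 °C; then Et3N·3HF, 0 °C → rt
Reagents that add atoms: N-(5-chloropyridin-2-yl)bis(trifluoromethanesulfonyl)imide O=S(=O)(N(c1ccc(Cl)cn1)S(=O)(=O)C(F)(F)F)C(F)(F)F
Why: kinetic deprotonation by the hindered amide base should occur at the methyl group (C17) and not at the tertiary C1–H, O-sulfonylation then fixes the C15=C17 double bond that becomes the exocyclic methylene, and buffered fluoride cleaves both silyl ethers in the same flask without harming the epoxide or the enol triflate.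

Step 11
Reactants: 22 diol enol triflate
Product: 23 (1S,3S,4S,13S,14S,7E,11E)-3,4-epoxy-13-hydroxycembra-7,11,15(17)-trien-16,14-olide
Conditions: Pd(PPh3)4 (10 mol %), CO (1 atm), Et3N (3 equiv), MeCN, 60 °C
Reagents that add atoms: carbon monoxide [C-]#[O+]
Why: carbonylative lactonisation of a hydroxy enol triflate (oxidative addition of zerovalent palladium to the C15–O bond, CO insertion, intramolecular alcoholysis of the acylpalladium) should give the α-methylene-γ-lactone through O14, five-membered closure being expected to be faster than six-membered closure through O13, with C1 and C14 untouched.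

Step 12
Reactants: 23 hydroxy lactone
Product: 24 target
Conditions: Ac2O, pyridine, DMAP (cat.), CH2Cl2, 0 °C → rt
Reagents that add atoms: acetic anhydride CC(=O)OC(C)=O
Why: DMAP-catalysed acetylation of the remaining secondary allylic alcohol under conditions routinely tolerated by α-methylene lactones and epoxides.

**Compound list**

1 | (2E,6E)-farnesol | OC/C=C(\C)CC/C=C(\C)CCC=C(C)C | starting material
2 | [(2S,3S)-3-[(3E)-4,8-dimethylnona-3,7-dien-1-yl]-3-methyloxiran-2-yl]methanol | OC[C@@H]1O[C@@]1(C)CC/C=C(\C)CCC=C(C)C | intermediate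
3 | [(2S,3S)-3-[(3E)-4,8-dimethylnona-3,7-dien-1-yl]-3-methyloxiran-2-yl]methyl trifluoromethanesulfonate | O=S(=O)(OC[C@@H]1O[C@@]1(C)CC/C=C(\C)CCC=C(C)C)C(F)(F)F | intermediate
4 | (trimethylsilyl)acetylene | C#C[Si](C)(C)C | starting material
5 | lithium (trimethylsilyl)acetylide | [Li]C#C[Si](C)(C)C | intermediate (not isolated)
6 | trimethyl[3-[(2S,3S)-3-[(3E)-4,8-dimethylnona-3,7-dien-1-yl]-3-methyloxiran-2-yl]prop-1-yn-1-yl]silane | C[Si](C)(C)C#CC[C@@H]1O[C@@]1(C)CC/C=C(\C)CCC=C(C)C | intermediate (not isolated)
7 | (2S,3S)-2-[(3E)-4,8-dimethylnona-3,7-dien-1-yl]-2-methyl-3-(prop-2-yn-1-yl)oxirane | C#CC[C@@H]1O[C@@]1(C)CC/C=C(\C)CCC=C(C)C | intermediate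
8 | (2E,6E)-2,6-dimethyl-9-[(2S,3S)-2-methyl-3-(prop-2-yn-1-yl)oxiran-2-yl]nona-2,6-dien-1-ol | C#CC[C@@H]1O[C@@]1(C)CC/C=C(\C)CC/C=C(\C)CO | intermediate
9 | (2E,6E)-2,6-dimethyl-9-[(2S,3S)-2-methyl-3-(prop-2-yn-1-yl)oxiran-2-yl]nona-2,6-dienal | C#CC[C@@H]1O[C@@]1(C)CC/C=C(\C)CC/C=C(\C)C=O | intermediate
10 | dicyclohexyl[(1E)-3-[(2S,3S)-3-[(3E,7E)-4,8-dimethyl-9-oxonona-3,7-dien-1-yl]-3-methyloxiran-2-yl]prop-1-en-1-yl]borane | B(C1CCCCC1)(C1CCCCC1)/C=C/C[C@@H]1O[C@@]1(C)CC/C=C(\C)CC/C=C(\C)C=O | intermediate (not isolated)
11 | ethyl[(1E)-3-[(2S,3S)-3-[(3E,7E)-4,8-dimethyl-9-oxonona-3,7-dien-1-yl]-3-methyloxiran-2-yl]prop-1-en-1-yl]zinc | CC[Zn]/C=C/C[C@@H]1O[C@@]1(C)CC/C=C(\C)CC/C=C(\C)C=O | intermediate (not isolated)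
12 | (1S,3E,5R,6E,10E,14S)-6,10,14-trimethyl-15-oxabicyclo[12.1.0]pentadeca-3,6,10-trien-5-ol | O[C@@H]1/C=C/C[C@@H]2O[C@@]2(C)CC/C=C(\C)CC/C=C1\C | intermediate
13 | acetaldoxime | CC=NO | starting material
14 | N-hydroxyacetimidoyl chloride | CC(Cl)=NO | intermediate (not isolated)
15 | bromomagnesium alkoxide of 12 | Br[Mg]O[C@@H]1/C=C/C[C@@H]2O[C@@]2(C)CC/C=C(\C)CC/C=C1\C | intermediate (not isolated)
16 | acetonitrile oxide | CC#[N+][O-] | intermediate (not isolated)
17 | (1S,3S,4S,13S,14S,7E,11E)-isoxazoline (3-methyl-4,5-dihydroisoxazole trans-fused at C1–C14, O on C14, 13-OH, 3,4-epoxide) | CC1=NO[C@H]2[C@H]1C[C@@H]1O[C@@]1(C)CC/C=C(\C)CC/C=C(\C)[C@@H]2O | intermediate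
18 | (1S,3S,4S,13S,14S)-13,14-dihydroxy N–H ketimine (1-(1-iminoethyl) at C1) | CC(=N)[C@@H]1C[C@@H]2O[C@@]2(C)CC/C=C(\C)CC/C=C(\C)[C@H](O)[C@H]1O | intermediate (not isolated)
19 | (1R,3S,4S,13S,14S,7E,11E)-1-acetyl-3,4-epoxy-13,14-diol | CC(=O)[C@@H]1C[C@@H]2O[C@@]2(C)CC/C=C(\C)CC/C=C(\C)[C@H](O)[C@H]1O | intermediate
20 | 13,14-bis(triethylsilyl) ether of 19 | CC(=O)[C@@H]1C[C@@H]2O[C@@]2(C)CC/C=C(\C)CC/C=C(\C)[C@H](O[Si](CC)(CC)CC)[C@H]1O[Si](CC)(CC)CC | intermediate
21 | 13,14-bis(triethylsilyl) ether of enol triflate 22 | C=C(OS(=O)(=O)C(F)(F)F)[C@@H]1C[C@@H]2O[C@@]2(C)CC/C=C(\C)CC/C=C(\C)[C@H](O[Si](CC)(CC)CC)[C@H]1O[Si](CC)(CC)CC | intermediate (not isolated)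
22 | (1R,3S,4S,13S,14S,7E,11E)-13,14-diol with 1-(trifluoromethanesulfonyloxy)ethenyl at C1 | C=C(OS(=O)(=O)C(F)(F)F)[C@@H]1C[C@@H]2O[C@@]2(C)CC/C=C(\C)CC/C=C(\C)[C@H](O)[C@H]1O | intermediate
23 | 13-O-deacetyl derivative of the target | C=C1C(=O)O[C@H]2[C@H]1C[C@@H]1O[C@@]1(C)CC/C=C(\C)CC/C=C(\C)[C@@H]2O | intermediate
24 | target | C=C1C(=O)O[C@H]2[C@H]1C[C@@H]1O[C@@]1(C)CC/C=C(\C)CC/C=C(\C)[C@@H]2OC(C)=O | target

**Step count and risks**

Total steps: 12. Longest linear sequence: 12 steps (from farnesol).

Steps most likely to fail: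

Step 7. The face selectivity may erode if the macrocycle does not populate the conformer that puts the C13–O bond in the chelating position; the small nitrile oxide may dimerise faster than it is captured; and bromide from the magnesium salts may open the 3,4-epoxide. The fallback sets out from 12 and returns at 17, and moves stereocontrol from the substrate to a reagent under halide-free conditions. Compound 12 is treated with Et2Zn to give the ethylzinc alkoxide of 12 F1. Diisopropyl tartrate (the enantiomer matched to the substrate) and a second equivalent of Et2Zn are added in CHCl3/dioxane at 0 °C, followed by slow addition of 14. The dipole should then be generated and delivered inside a chiral zinc tartrate assembly that binds both the allylic alkoxide and the nitrile oxide oxygen, so the face is chosen by the tartrate and not by the ring conformation; aqueous NH4Cl work-up gives 17.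

Step 6. Intermolecular addition may compete with ring closure, ethyl may transfer from zinc to the enal, the dialkylborane may reduce the enal during hydroboration, and catalyst control over C13 may be incomplete. The fallback sets out from 8 and returns at 12, closing the ring by a Nozaki–Hiyama–Kishi reaction and setting C13 afterwards. Hydrozirconation of 8 with Cp2Zr(H)Cl (2.2 equiv, THF) and iodinolysis with I2 should give (2E,6E)-9-[(2S,3S)-3-[(2E)-3-iodoprop-2-en-1-yl]-2-methyloxiran-2-yl]-2,6-dimethylnona-2,6-dien-1-ol F2. MnO2 gives the corresponding iodo enal F3. CrCl2 with catalytic NiCl2 in DMSO/THF at high dilution should close the ring to 12 together with the (13S)-epimer of 12 F4. MnO2 oxidation of the mixture gives the cross-conjugated macrocyclic dienone F5, and Corey–Bakshi–Shibata reduction ((S)-2-methyl-CBS-oxazaborolidine, catecholborane, toluene, −78 °C, the 2-methylalkenyl arm expected to act as the larger group) should return 12.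

Step 11. The acylpalladium may be captured by the C13 hydroxyl to give the six-membered lactone, and the free diol may slow the catalyst. The fallback sets out from 21 (isolated by leaving out the fluoride treatment in step 10) and returns at 23; it brings in C16 intermolecularly and closes the lactone under equilibrating conditions. Methoxycarbonylation (Pd(OAc)2, 1,3-bis(diphenylphosphino)propane, CO, MeOH, Et3N, DMF, 50 °C) should give the methyl 2-substituted acrylate with both silyl ethers intact F6. Et3N·3HF in MeCN then gives the 13,14-dihydroxy methyl ester F7, which should lactonise spontaneously or with a trace of pyridinium p-toluenesulfonate in CH2Cl2 to the thermodynamically preferred five-membered lactone 23.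

**Further compounds**

F1 | step 7 | ethylzinc alkoxide of 12 | CC[Zn]O[C@@H]1/C=C/C[C@@H]2O[C@@]2(C)CC/C=C(\C)CC/C=C1\C
F2 | step 6 | (2E,6E)-9-[(2S,3S)-3-[(2E)-3-iodoprop-2-en-1-yl]-2-methyloxiran-2-yl]-2,6-dimethylnona-2,6-dien-1-ol | I/C=C/C[C@@H]1O[C@@]1(C)CC/C=C(\C)CC/C=C(\C)CO
F3 | step 6 | (2E,6E)-9-[(2S,3S)-3-[(2E)-3-iodoprop-2-en-1-yl]-2-methyloxiran-2-yl]-2,6-dimethylnona-2,6-dienal | I/C=C/C[C@@H]1O[C@@]1(C)CC/C=C(\C)CC/C=C(\C)C=O
F4 | step 6 | (1S,3E,5S,6E,10E,14S)-6,10,14-trimethyl-15-oxabicyclo[12.1.0]pentadeca-3,6,10-trien-5-ol (13-epimer of 12) | O[C@H]1/C=C/C[C@@H]2O[C@@]2(C)CC/C=C(\C)CC/C=C1\C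
F5 | step 6 | (1S,3E,6E,10E,14S)-6,10,14-trimethyl-15-oxabicyclo[12.1.0]pentadeca-3,6,10-trien-5-one | O=C1/C=C/C[C@@H]2O[C@@]2(C)CC/C=C(\C)CC/C=C1\C
F6 | step 11 | methyl 2-substituted acrylate, 13,14-bis(triethylsilyl) ether (CO2Me in place of OTf of 21) | C=C(C(=O)OC)[C@@H]1C[C@@H]2O[C@@]2(C)CC/C=C(\C)CC/C=C(\C)[C@H](O[Si](CC)(CC)CC)[C@H]1O[Si](CC)(CC)CC
F7 | step 11 | methyl 2-substituted acrylate, 13,14-diol | C=C(C(=O)OC)[C@@H]1C[C@@H]2O[C@@]2(C)CC/C=C(\C)CC/C=C(\C)[C@H](O)[C@H]1O
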